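## Retrosynthetic overview

1. The cyclopentane is made last: the oxirane of (5S,6R)-cis-5,6-epoxy-5,6-dihydrolycopene opens at C6 to a polyene-stabilised cation, the C1=C2 olefin adds anti, and C16–H is lost. This step sets C6 and C2; C5 is carried over from the oxirane.
2. The C40 epoxide comes from a C7=C8 Wittig union of a C30 polyenyl ylide with a C10 cis-epoxy aldehyde.
3. The epoxy aldehyde comes from nerol by Sharpless epoxidation (sets C5 and C6 of the oxirane) and oxidation.
4. The C30 phosphonium salt comes from a C25 apo-lycopenal plus a C5 dienyl-metal, then vinylogous carbinol-to-phosphonium transposition; the C25 aldehyde comes from pseudoionone (C15 salt) and the C10 dialdehyde.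
5. Ring order: oxirane first (step 6), cyclopentane last (step 9), formed as the oxirane is consumed.

Assumption: carotenoid numbering is used (target = (2S,5S,6R), all-E polyene), and commercial pseudoionone is taken as its (3E,5E) isomer. All polyene work is done in the dark under argon.

## Route

Step 1
Reactants: 1 pseudoionone [(3E,5E)-6,10-dimethylundeca-3,5,9-trien-2-one]
Product: 2 vinyl-ψ-ionol [(4E,6E)-3,7,11-trimethyldodeca-1,4,6,10-tetraen-3-ol; racemic]
Conditions: CH2=CHMgBr (1.2 equiv), THF, −20 to 0 °C; then H2O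
Reagents that add atoms: vinylmagnesium bromide, C=C[Mg]Br
Why: Grignard 1,2-addition to the dienone carbonyl; the new carbinol centre is racemic and is destroyed in step 2.

Step 2
Reactants: 2 vinyl-ψ-ionol
Product: 3 [(2E,4E,6E)-3,7,11-trimethyldodeca-2,4,6,10-tetraen-1-yl]triphenylphosphonium bromide (C15 salt)
Conditions: PPh3·HBr, MeOH, 0 °C to rt; crystallise (2E) salt from EtOAc
Reagents that add atoms: triphenylphosphine hydrobromide, Br.c1ccc(cc1)P(c1ccccc1)c1ccccc1
Why: Acid ionisation of the tertiary vinyl carbinol gives a pentadienyl cation that PPh3 captures at the terminal CH2 (allylic transposition to the conjugated phosphonium salt, the vitamin A type salt formation).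

Step 3
Reactants: 3 C15 salt; 4 (2E,4E,6E)-2,7-dimethylocta-2,4,6-trienedial (C10 dial, 3 equiv)
Product: 6 12'-apo-ψ-caroten-12'-al [(2E,4E,6E,8E,10E,12E,14E)-2,7,11,15,19-pentamethylicosa-2,4,6,8,10,12,14,18-octaenal; C25 aldehyde], via C15 ylide 5 (not isolated)
Conditions: NaOMe, CH2Cl2/MeOH, 0 °C, slow addition of 3 to excess 4; filter off lycopene, recover 4
Reagents that add atoms: none
Why: Wittig olefination; excess symmetrical dialdehyde favours mono-condensation, and the first olefination deactivates the remaining vinylogous aldehyde.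

Step 4
Reactants: 6 C25 aldehyde; 7 2-methylbut-1-en-3-yne
Product: 10 (3E,6E,8E,10E,12E,14E,16E,18E)-2,6,11,15,19,23-hexamethyltetracosa-1,3,6,8,10,12,14,16,18,22-decaen-5-ol (racemic C30 dienyl carbinol), via dienylzirconocene chloride 8 (not isolated), via dienyl(methyl)zinc 9 (not isolated)
Conditions: 7, Cp2Zr(H)Cl, CH2Cl2, rt; Me2Zn, toluene, −65 °C; then 6, 0 °C; H2O/NaHCO3; used crude
Reagents that add atoms: none
Why: Syn, anti-Markovnikov hydrozirconation of the terminal alkyne gives the (E)-dienyl zirconocene, and Zr-to-Zn transmetalation gives an alkenylzinc that adds 1,2 to the polyenal; the new carbinol centre is racemic and is erased in step 5.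

Step 5
Reactants: 10 C30 dienyl carbinol
Product: 11 [(2E,4E,6E,8E,10E,12E,14E,16E,18E)-2,6,11,15,19,23-hexamethyltetracosa-2,4,6,8,10,12,14,16,18,22-decaen-1-yl]triphenylphosphonium bromide (C30 salt)
Conditions: PPh3·HBr, MeOH/CH2Cl2, 0 °C to rt; crystallise
Reagents that add atoms: triphenylphosphine hydrobromide, Br.c1ccc(cc1)P(c1ccccc1)c1ccccc1
Why: Ionisation of the doubly allylic carbinol gives a delocalised polyenyl cation that PPh3 captures at the unhindered terminal CH2 (vinylogous version of the step 2 transposition), giving the fully conjugated primary phosphonium salt.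

Step 6
Reactants: 12 nerol [(2Z)-3,7-dimethylocta-2,6-dien-1-ol]
Product: 13 (2R,3S)-2,3-epoxynerol {[(2R,3S)-3-methyl-3-(4-methylpent-3-en-1-yl)oxiran-2-yl]methanol}
Conditions: Ti(OiPr)4 (5 mol%), D-(−)-diisopropyl tartrate (6 mol%), t-BuOOH, 4 Å molecular sieves, CH2Cl2, −20 °C
Reagents that add atoms: tert-butyl hydroperoxide, CC(C)(C)OO
Why: Sharpless asymmetric epoxidation; the D-tartrate catalyst delivers oxygen to the allylic alcohol face that gives the (2R,3S) cis-oxirane (about 90–94% ee expected), and the remote 6,7-olefin is not touched.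

Step 7
Reactants: 13 (2R,3S)-2,3-epoxynerol
Product: 14 (2S,3S)-3-methyl-3-(4-methylpent-3-en-1-yl)oxirane-2-carbaldehyde (cis-epoxy aldehyde)
Conditions: PhI(OAc)2 (1.1 equiv), TEMPO (10 mol%), CH2Cl2, 0 °C to rt; NaHCO3 wash; used at once
Reagents that add atoms: none
Why: Oxoammonium (TEMPO) oxidation of the primary alcohol under near-neutral conditions leaves the oxirane and its two stereocentres intact (the descriptor at C2 changes only through priorities).

Step 8
Reactants: 11 C30 salt; 14 cis-epoxy aldehyde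
Product: 16 (5S,6R)-5,6-epoxy-5,6-dihydro-ψ,ψ-carotene (cis-oxirane; 7E shown with some 7Z), via C30 ylide 15 (not isolated)
Conditions: KOtBu, THF, −78 °C; then 14, −78 to −20 °C; pH 7 buffer; Et3N-deactivated neutral alumina
Reagents that add atoms: none
Why: Wittig olefination of an α,β-epoxy aldehyde with a polyenyl ylide at low temperature (the way leukotriene-type vinyl oxiranes are made); carbonyl addition outruns attack on the oxirane and neither stereocentre is touched.

Step 9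
Reactants: 16 (5S,6R)-cis-5,6-epoxy-5,6-dihydro-ψ,ψ-carotene
Product: 18 (2S,5S,6R)-1,16-didehydro-1,2,5,6-tetrahydro-2,6-cyclo-ψ,ψ-caroten-5-ol (target CNP0222499.1), via trimethylsilyl ether 17 (not isolated)
Conditions: TMSOTf (1.2 equiv), 2,6-di-tert-butyl-4-methylpyridine (2 equiv), CH2Cl2, −78 °C; then K2CO3, MeOH, 0 °C to rt; then EtOH, 70 °C (Z to E), crystallise
Reagents that add atoms: none
Why: Proposed new method: O-silylation turns the oxirane into a leaving group and the C6–O bond ionises towards the undecaene-stabilised cation while the C1=C2 olefin adds from the back side (inversion at C6 of the cis-oxirane puts the chain cis to the C5 oxygen, giving 6R with 5S unchanged), the olefin orients its CMe2 end away from both the chain and the bulky OSiMe3 (giving 2S), and because the resulting C1 cation is trans to oxygen it cannot close to the 1,5-ether and is deprotonated at C16 by the hindered pyridine to the isopropenyl group; the closest known reactions are the acid-induced rearrangement of lycopene 5,6-epoxide to 2,6-cyclolycopene end groups and silyl triflate/hindered pyridine epoxide–alkene cyclisations ended by proton loss.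

## Compound list

1 | pseudoionone, (3E,5E)-6,10-dimethylundeca-3,5,9-trien-2-one | CC(=O)/C=C/C=C(\C)CCC=C(C)C | starting material
2 | vinyl-ψ-ionol, (4E,6E)-3,7,11-trimethyldodeca-1,4,6,10-tetraen-3-ol (racemic) | C=CC(C)(O)/C=C/C=C(\C)CCC=C(C)C | intermediate
3 | [(2E,4E,6E)-3,7,11-trimethyldodeca-2,4,6,10-tetraen-1-yl]triphenylphosphonium bromide | [Br-].CC(C)=CCC/C(C)=C/C=C/C(C)=C/C[P+](c1ccccc1)(c1ccccc1)c1ccccc1 | intermediate
4 | (2E,4E,6E)-2,7-dimethylocta-2,4,6-trienedial | O=C/C(C)=C/C=C/C=C(\C)C=O | starting material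
5 | C15 ylide, [(2E,4E,6E)-3,7,11-trimethyldodeca-2,4,6,10-tetraen-1-ylidene]triphenylphosphorane | CC(C)=CCC/C(C)=C/C=C/C(C)=C/C=P(c1ccccc1)(c1ccccc1)c1ccccc1 | intermediate (not isolated)
6 | 12'-apo-ψ-caroten-12'-al (all-E C25 aldehyde) | O=C/C(C)=C/C=C/C=C(C)/C=C/C=C(C)/C=C/C=C(\C)CCC=C(C)C | intermediate
7 | 2-methylbut-1-en-3-yne | C=C(C)C#C | starting material
8 | chlorobis(cyclopentadienyl)[(1E)-3-methylbuta-1,3-dien-1-yl]zirconium | C=C(C)/C=C/[Zr](Cl)(C1C=CC=C1)C1C=CC=C1 | intermediate (not isolated)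
9 | methyl[(1E)-3-methylbuta-1,3-dien-1-yl]zinc | C=C(C)/C=C/[Zn]C | intermediate (not isolated)
10 | (3E,6E,8E,10E,12E,14E,16E,18E)-2,6,11,15,19,23-hexamethyltetracosa-1,3,6,8,10,12,14,16,18,22-decaen-5-ol (racemic) | C=C(C)/C=C/C(O)/C(C)=C/C=C/C=C(C)/C=C/C=C(C)/C=C/C=C(\C)CCC=C(C)C | intermediate
11 | [(2E,4E,6E,8E,10E,12E,14E,16E,18E)-2,6,11,15,19,23-hexamethyltetracosa-2,4,6,8,10,12,14,16,18,22-decaen-1-yl]triphenylphosphonium bromide | [Br-].c1ccc(cc1)[P+](c1ccccc1)(c1ccccc1)C/C(C)=C/C=C/C(C)=C/C=C/C=C(C)/C=C/C=C(C)/C=C/C=C(\C)CCC=C(C)C | intermediate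
12 | nerol, (2Z)-3,7-dimethylocta-2,6-dien-1-ol | OC/C=C(/C)CCC=C(C)C | starting material
13 | [(2R,3S)-3-methyl-3-(4-methylpent-3-en-1-yl)oxiran-2-yl]methanol | OC[C@H]1O[C@@]1(C)CCC=C(C)C | intermediate
14 | (2S,3S)-3-methyl-3-(4-methylpent-3-en-1-yl)oxirane-2-carbaldehyde | O=C[C@H]1O[C@@]1(C)CCC=C(C)C | intermediate
15 | C30 ylide, [(2E,4E,6E,8E,10E,12E,14E,16E,18E)-2,6,11,15,19,23-hexamethyltetracosa-2,4,6,8,10,12,14,16,18,22-decaen-1-ylidene]triphenylphosphorane | c1ccc(cc1)P(c1ccccc1)(c1ccccc1)=C/C(C)=C/C=C/C(C)=C/C=C/C=C(C)/C=C/C=C(C)/C=C/C=C(\C)CCC=C(C)C | intermediate (not isolated)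
16 | (5S,6R)-5,6-epoxy-5,6-dihydro-ψ,ψ-carotene (cis-oxirane, all-E polyene) | CC(C)=CCC[C@]1(C)O[C@@H]1/C=C/C(C)=C/C=C/C(C)=C/C=C/C=C(C)/C=C/C=C(C)/C=C/C=C(\C)CCC=C(C)C | intermediate
17 | trimethylsilyl ether of 18, (1S,2R,3S)-1-methyl-2-polyenyl-3-(prop-1-en-2-yl)-1-(trimethylsilyloxy)cyclopentane | C=C(C)[C@H]1CC[C@](C)(O[Si](C)(C)C)[C@@H]1/C=C/C(C)=C/C=C/C(C)=C/C=C/C=C(C)/C=C/C=C(C)/C=C/C=C(\C)CCC=C(C)C | intermediate (not isolated)
18 | (1S,2R,3S)-1-methyl-2-[(1E,3E,5E,7E,9E,11E,13E,15E,17E,19E)-3,7,12,16,20,24-hexamethylpentacosa-1,3,5,7,9,11,13,15,17,19,23-undecaen-1-yl]-3-(prop-1-en-2-yl)cyclopentan-1-ol | C=C(C)[C@H]1CC[C@](C)(O)[C@@H]1/C=C/C(C)=C/C=C/C(C)=C/C=C/C=C(C)/C=C/C=C(C)/C=C/C=C(\C)CCC=C(C)C | target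

## Step count

Total steps: 9. Longest linear sequence: 7 (1 → 2 → 3 → 6 → 10 → 11 → 16 → 18).

## Three steps most likely to fail, with fallbacks

**Step 9 (key cyclisation).** The cation may cyclise in a mode with C1 cis to oxygen and close to 1,5-ethers, the ring closure may reverse, or the polyene may degrade. The fallback sets out from salt 11 and comes back at 18. Commercial (S)-(−)-limonene F1 is epoxidised at the ring olefin (mCPBA, CH2Cl2, 0 °C) to (4S)-limonene 1,2-oxide F2. H5IO6 in THF/H2O cleaves this to (3S)-6-oxo-3-(prop-1-en-2-yl)heptanal F3. Equilibrating intramolecular aldol addition (K2CO3, MeOH, 0 °C, stopped before dehydration) gives (1R,2S,5S)-2-hydroxy-2-methyl-5-(prop-1-en-2-yl)cyclopentane-1-carbaldehyde F4, the isomer with CHO trans to both the isopropenyl and the methyl group. Wittig condensation of F4 with salt 11 (through ylide 15) in refluxing 1,2-epoxybutane needs no strong base and so spares the β-hydroxy aldehyde; it gives 18 directly.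

**Step 8 (Wittig on the epoxy aldehyde).** The basic C30 ylide may open or epimerise 14, and 16 is acid-labile. The fallback sets out from 14 and comes back at 16, moving the union to C11=C12. Aldehyde 14 is lengthened with the stabilised anion of triethyl 3-methyl-4-phosphonocrotonate (NaH, THF, 0 °C) to ethyl (2E,4E)-3-methyl-5-[(2R,3S)-3-methyl-3-(4-methylpent-3-en-1-yl)oxiran-2-yl]penta-2,4-dienoate F5. i-Bu2AlH at −78 °C gives the epoxy dienol F6, and MnO2 gives the epoxy dienal F7. In parallel, aldehyde 6 is reduced with NaBH4 to 12'-apo-ψ-caroten-12'-ol F8 and converted with PPh3·HBr into the C25 phosphonium bromide F9. Its ylide, the C25 ylide F10 (NaOMe, CH2Cl2/MeOH, 0 °C), condenses with F7 to give 16.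

**Step 5 (vinylogous phosphonium formation; also replaces step 4).** PPh3 may attack internal positions of the long cation or give inseparable E/Z salts. The fallback sets out from 6 and comes back at 11, using only stabilised ylides and a primary alcohol. Aldehyde 6 and Ph3P=CHCHO (toluene, 80 °C) give 10'-apo-ψ-caroten-10'-al F11. Ph3P=C(CH3)CO2Et then gives ethyl 8'-apo-ψ-caroten-8'-oate F12. i-Bu2AlH (CH2Cl2, −78 °C) gives 8'-apo-ψ-caroten-8'-ol F13, and PPh3·HBr converts this primary allylic alcohol into 11 without transposition.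

## Further compounds

F1 | step 9 | (S)-(−)-limonene | CC1=CC[C@H](CC1)C(C)=C
F2 | step 9 | (4S)-limonene 1,2-oxide (cis/trans oxirane mixture) | CC12CC[C@@H](CC1O2)C(C)=C
F3 | step 9 | (3S)-6-oxo-3-(prop-1-en-2-yl)heptanal | CC(=O)CC[C@@H](CC=O)C(C)=C
F4 | step 9 | (1R,2S,5S)-2-hydroxy-2-methyl-5-(prop-1-en-2-yl)cyclopentane-1-carbaldehyde | C=C(C)[C@H]1CC[C@](C)(O)[C@@H]1C=O
F5 | step 8 | ethyl (2E,4E)-3-methyl-5-[(2R,3S)-3-methyl-3-(4-methylpent-3-en-1-yl)oxiran-2-yl]penta-2,4-dienoate | CCOC(=O)/C=C(C)/C=C/[C@H]1O[C@@]1(C)CCC=C(C)C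
F6 | step 8 | (2E,4E)-3-methyl-5-[(2R,3S)-3-methyl-3-(4-methylpent-3-en-1-yl)oxiran-2-yl]penta-2,4-dien-1-ol | OC/C=C(C)/C=C/[C@H]1O[C@@]1(C)CCC=C(C)C
F7 | step 8 | (2E,4E)-3-methyl-5-[(2R,3S)-3-methyl-3-(4-methylpent-3-en-1-yl)oxiran-2-yl]penta-2,4-dienal | O=C/C=C(C)/C=C/[C@H]1O[C@@]1(C)CCC=C(C)C
F8 | step 8 | 12'-apo-ψ-caroten-12'-ol (all-E C25 alcohol) | OC/C(C)=C/C=C/C=C(C)/C=C/C=C(C)/C=C/C=C(\C)CCC=C(C)C
F9 | step 8 | [(2E,4E,6E,8E,10E,12E,14E)-2,7,11,15,19-pentamethylicosa-2,4,6,8,10,12,14,18-octaen-1-yl]triphenylphosphonium bromide | [Br-].c1ccc(cc1)[P+](c1ccccc1)(c1ccccc1)C/C(C)=C/C=C/C=C(C)/C=C/C=C(C)/C=C/C=C(\C)CCC=C(C)C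
F10 | step 8 | C25 ylide, [(2E,4E,6E,8E,10E,12E,14E)-2,7,11,15,19-pentamethylicosa-2,4,6,8,10,12,14,18-octaen-1-ylidene]triphenylphosphorane | c1ccc(cc1)P(c1ccccc1)(c1ccccc1)=C/C(C)=C/C=C/C=C(C)/C=C/C=C(C)/C=C/C=C(\C)CCC=C(C)C
F11 | step 5 | 10'-apo-ψ-caroten-10'-al (all-E C27 aldehyde) | O=C/C=C/C(C)=C/C=C/C=C(C)/C=C/C=C(C)/C=C/C=C(\C)CCC=C(C)C
F12 | step 5 | ethyl 8'-apo-ψ-caroten-8'-oate (all-E C30 ester) | CCOC(=O)/C(C)=C/C=C/C(C)=C/C=C/C=C(C)/C=C/C=C(C)/C=C/C=C(\C)CCC=C(C)C
F13 | step 5 | 8'-apo-ψ-caroten-8'-ol (all-E C30 alcohol) | OC/C(C)=C/C=C/C(C)=C/C=C/C=C(C)/C=C/C=C(C)/C=C/C=C(\C)CCC=C(C)C
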